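The readings stem from a simulated flask for an exercise, noise included.

Wednesday's flask charges 6.00 parts of second nucleophile per part of first and Monday's 1.50, and this ratio is what I watch in both.

| setting | birch | ash | Wednesday's | Monday's |
|---|---|---|---|---|
| starting material | 0.050 M | 0.050 M | 0.050 M | 0.050 M |
| first nucleophile | 1.2 equiv | 1.2 equiv | 1.20 equiv | 1.20 equiv |
| second nucleophile | 2.6 equiv | 11 equiv | 7.20 equiv | 1.80 equiv |
| protic impurity | 2.5 mM | 2.5 mM | 2.50 mM | 2.50 mM |
| temperature | 65 °C | 90 °C |  |  |
| remark | run made earlier | run made earlier | at 70 °C throughout | at 70 °C until 50 min, from then on at 110 °C |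
| time |  |  | 2.5 h | 2.5 h |

* which one finishes higher in amount of target, in percent of the starting material charged ("neither" within 2 percentage points) (Wednesday's / Monday's / neither)
* amount of target at the end, in percent of the starting material charged, Wednesday's
* amount of target at the end, in percent of the starting material charged, Monday's

- reactions considered so far: starting material + protic impurity -> quenched substrate; second nucleophile + intermediate -> other capture product; first nucleophile + intermediate -> target; starting material -> intermediate

| run | time / min | target / % | starting material / % |
|---|---|---|---|
| birch | 5.00 | 12.9 | 68.1 |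
| birch | 15.0 | 36.4 | 33.8 |
| birch | 25.0 | 45.3 | 16.6 |
| birch | 40.0 | 49.3 | 5.9 |
| birch | 60.0 | 50.6 | 0.7 |
| birch | 80.0 | 53.8 | 0.6 |
| ash | 4.00 | 27.1 | 7.1 |
| ash | 10.0 | 30.8 | 0 |
| ash | 15.0 | 28.6 | 0 |
| ash | 20.0 | 31.9 | 0 |
| ash | 30.0 | 30.9 | 1.2 |

(scatter of a reading: 1 percentage point)

I read the birch table downward. Starting material falls from 33.8 % at 15.0 min to 5.9 % at 40.0 min, which gives a decay constant of 0.0698 /min, and its last rows hold target near 52.2 %. In the ash table the first row gives 0.661 /min, and the rows from 10.0 min onward average 30.5 % target.

The large part is the split of the intermediate; the small part is the impurity, which can take 5.00 % of the charge, and I count that whole allowance as lost. The rest is target or other capture product, in fractions of the charge. So I carry the capture ratio, the selectivity factor: how many times more readily the intermediate takes first nucleophile than second at equal amounts. Each nucleophile is used up as it captures, so this ratio equals the logarithmic fall of the first over that of the second. That gives 3.17 in the birch run and 4.87 in the ash run. Interpolated to 70 °C, it is 3.46.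

For Monday's flask the same interpolation gives 0.109 /min, so I estimate that 0.420 % of the starting material is left at 50 min, less than the impurity allowance. I therefore use the 70 °C ratio for Monday's too.

With the charged amounts, Wednesday's gives 34.7 % target and Monday's 66.3 %. The correction replaces each charge by its mean over the run, which brings Wednesday's to 32.3 % and Monday's to 61.2 %.

The forecast names Monday's, with Wednesday's at 32 % (29 % to 36 %) and Monday's at 61 % (53 % to 66 %). It takes a ratio of 3.4 where I take 3.46, and says of Monday's that “Later heating should change little”.

The flasks give 32.3 % for Wednesday's and 61.6 % for Monday's, so Monday's finishes higher. Monday's already held 61.3 % target at the change of temperature, and the departure from the starting temperature makes no difference worth watching.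

    starting material + protic impurity → quenched substrate (k = 226 /M/h, Ea = 62.0 kJ/mol)
    second nucleophile + intermediate → other capture product (k = 491 /M/h, Ea = 51.0 kJ/mol)
    first nucleophile + intermediate → target (k = 1660 /M/h, Ea = 66.0 kJ/mol)
    starting material → intermediate (k = 6.78 /h, Ea = 93.0 kJ/mol)
    (constants at 70 °C)

Take a neighbour of Wednesday's flask, the same but with 29.0 equiv of second nucleophile. The capture ratio of 3.46 gives 11.9 % target from the charges and 11.5 % with the mean amounts, a correction smaller than Monday's. That neighbour ends at 11.4 % target.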